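Numbering (indene): C1 CHMe, C2=C3 (Et on C3), C3a and C7a at the ring fusion, C4 (Me, CO2H), C5 (Et, chain C1'–C4'), C6=C7 (Me on C7).
Enabling feature: C5 of the cyclohexene ring is bonded to two sp2 CH carbons, C6 inside the ring and C1' of the side chain. Cutting C6=C7 and C2'–C3' therefore leaves an ethyl divinyl carbon that is not a stereocentre.
Cuts, in retrosynthetic order: ester O–CH3, C2'–C3' (Heck), C6=C7 (metathesis), C4–C5 (second Ireland–Claisen), C3a–C4 (first Ireland–Claisen), C3–Et (Negishi), C1–Me and C7a–C7 (conjugate addition/alkylation).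
Forward: the five-membered ring is bought as a cyclopentenone and substituted, and the C4–C5 arm is grown on it by two sigmatropic shifts. The six-membered ring closes in step 13 and the phenyldienyl chain is completed last.
Stereochemistry: C7a is set anti to the silyloxy group of the (S)-enone and C1 anti to C7a. The C2 carbinol comes from a CBS reduction and passes its configuration to C3a by suprafacial transfer. C4 comes from face selection under allylic strain, C5 from a chiral Mo alkylidene that picks one vinyl group, and the E,E-diene from the Heck step and the bromide.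

Key step: step 13

Remark: conjugate addition anti to the silyloxy group maps the carbinol carbon of the enone onto C3a, so its (S)-enantiomer is required; it is sold like its antipode.
Remark: which antipode of the aryloxide ligand is matched with the metathesis substrate cannot be derived on paper; both antipodes are available.

Step 1
Reactants: 1 (S)-4-(tert-butyldimethylsilyloxy)cyclopent-2-en-1-one; 2 isopropenylmagnesium bromide
Product: 4 (2S,3R,4S)-4-(tert-butyldimethylsilyloxy)-2-methyl-3-(prop-1-en-2-yl)cyclopentan-1-one, via bromomagnesium enolate 3 (not isolated)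
Conditions: CuBr·SMe2 (cat.), THF, −78 °C; then MeI, HMPA, −78 → −20 °C
Reagents that add atoms: iodomethane, CI
Why: Copper-catalysed conjugate addition with enolate alkylation (three-component coupling): the organocopper species adds to the enone face anti to the silyloxy group and sets C7a, and the regiodefined enolate 3 is methylated anti to the new isopropenyl group, which sets C1 in the stable all-trans array.

Step 2
Reactants: 4 (2S,3R,4S)-4-(tert-butyldimethylsilyloxy)-2-methyl-3-(prop-1-en-2-yl)cyclopentan-1-one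
Product: 5 (4R,5S)-5-methyl-4-(prop-1-en-2-yl)cyclopent-2-en-1-one
Conditions: DBU, CH2Cl2, 0 °C, short contact time
Reagents that add atoms: none
Why: E1cB β-elimination of the silyloxy group from a β-silyloxy ketone, in which the methyl centre already holds its stable trans position and brief exposure at 0 °C should spare the doubly allylic C7a–H.

Step 3
Reactants: 5 (4R,5S)-5-methyl-4-(prop-1-en-2-yl)cyclopent-2-en-1-one
Product: 6 (4S,5S)-2-iodo-5-methyl-4-(prop-1-en-2-yl)cyclopent-2-en-1-one
Conditions: I2, pyridine/CH2Cl2 (1:1), 0 °C → rt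
Reagents that add atoms: iodine, II
Why: α-Iodination of an enone by amine addition, iodination and elimination, which touches only the enone α-CH (later C3) and should leave the isolated isopropenyl group and both stereocentres alone.

Step 4
Reactants: 6 (4S,5S)-2-iodo-5-methyl-4-(prop-1-en-2-yl)cyclopent-2-en-1-one; 7 ethylzinc bromide
Product: 8 (4R,5S)-2-ethyl-5-methyl-4-(prop-1-en-2-yl)cyclopent-2-en-1-one
Conditions: Pd(dppf)Cl2 (cat.), THF, rt → 40 °C
Reagents that add atoms: none
Why: Negishi coupling of an α-iodoenone with an alkylzinc halide, which needs no base and so protects the epimerisable centres, while the wide-bite-angle ligand favours reductive elimination over β-hydride loss from the ethyl group.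

Step 5
Reactants: 8 (4R,5S)-2-ethyl-5-methyl-4-(prop-1-en-2-yl)cyclopent-2-en-1-one
Product: 9 (1S,4R,5S)-2-ethyl-5-methyl-4-(prop-1-en-2-yl)cyclopent-2-en-1-ol
Conditions: (R)-Me-CBS (cat.), catecholborane, toluene, −78 °C; MeOH, then aq. NaHCO3
Reagents that add atoms: none
Why: CBS reduction of an α-substituted cyclopentenone (1,2-selective): with the ethyl-bearing alkenyl arm as the large group, the (R)-catalyst delivers hydride to the face anti to the neighbouring methyl group, in line with the substrate bias, to give the carbinol cis to that methyl, and catecholborane should not hydroborate at this temperature.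

Step 6
Reactants: 9 (1S,4R,5S)-2-ethyl-5-methyl-4-(prop-1-en-2-yl)cyclopent-2-en-1-ol; 10 propanoyl chloride
Product: 11 (1S,4R,5S)-2-ethyl-5-methyl-4-(prop-1-en-2-yl)cyclopent-2-en-1-yl propanoate
Conditions: Et3N, DMAP (cat.), CH2Cl2, 0 °C
Reagents that add atoms: none
Why: DMAP-catalysed O-acylation of a secondary allylic alcohol, which leaves the C–O bond and its configuration untouched.

Step 7
Reactants: 11 (1S,4R,5S)-2-ethyl-5-methyl-4-(prop-1-en-2-yl)cyclopent-2-en-1-yl propanoate
Product: 14 2-[(1S,4R,5S)-2-ethyl-4-methyl-5-(prop-1-en-2-yl)cyclopent-2-en-1-yl]propanoic acid (both epimers at the α-carbon), via silyl ketene acetal 12 (not isolated), via trimethylsilyl ester 13 (not isolated)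
Conditions: LDA, THF, −78 °C; TMSCl; −78 °C → rt; aq. citric acid
Reagents that add atoms: chlorotrimethylsilane, C[Si](C)(C)Cl (its silyl group stays only in 12 and 13)
Why: Ireland–Claisen rearrangement: the suprafacial [3,3] shift forms C3a–C4 on the ring face that carried the oxygen, trans to the isopropenyl group, and moves the alkene to C2=C3, while the α-carbon configuration does not matter because it is planarised again in step 11.

Step 8
Reactants: 15 pent-2-yn-1-ol
Product: 17 (Z)-3-iodopent-2-en-1-ol, via cyclic alkenyl aluminate 16 (not isolated)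
Conditions: Red-Al, THF, 0 °C → rt; then I2, THF, −78 → 0 °C
Reagents that add atoms: iodine, II; Red-Al, [Na+].[AlH2-](OCCOC)OCCOC (its atoms stay only in 16)
Why: Hydroxyl-directed trans-hydroalumination of a propargylic alcohol places aluminium on C3 in the five-membered chelate 16, and iodinolysis of the C–Al bond proceeds with retention.

Step 9
Reactants: 17 (Z)-3-iodopent-2-en-1-ol; 18 vinylboronic acid pinacol ester
Product: 19 (2Z)-3-ethylpenta-2,4-dien-1-ol
Conditions: Pd(dppf)Cl2 (cat.), K2CO3, THF/H2O, 50 °C
Reagents that add atoms: none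
Why: Suzuki–Miyaura coupling of an alkenyl iodide that tolerates the free alcohol; the retained alkene geometry has no consequence later, because the carbon that bears ethyl and vinyl gains a second vinyl group in step 11.

Step 10
Reactants: 14 2-[(1S,4R,5S)-2-ethyl-4-methyl-5-(prop-1-en-2-yl)cyclopent-2-en-1-yl]propanoic acid; 19 (2Z)-3-ethylpenta-2,4-dien-1-ol
Product: 20 (2Z)-3-ethylpenta-2,4-dien-1-yl 2-[(1S,4R,5S)-2-ethyl-4-methyl-5-(prop-1-en-2-yl)cyclopent-2-en-1-yl]propanoate
Conditions: DCC, DMAP (cat.), CH2Cl2, 0 °C → rt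
Reagents that add atoms: none
Why: Steglich esterification of an α-branched acid with an unhindered primary allylic alcohol under neutral conditions that the diene should survive.

Step 11
Reactants: 20 (2Z)-3-ethylpenta-2,4-dien-1-yl 2-[(1S,4R,5S)-2-ethyl-4-methyl-5-(prop-1-en-2-yl)cyclopent-2-en-1-yl]propanoate
Product: 23 (2R)-3-ethenyl-3-ethyl-2-[(1R,4R,5S)-2-ethyl-4-methyl-5-(prop-1-en-2-yl)cyclopent-2-en-1-yl]-2-methylpent-4-enoic acid, via silyl ketene acetal 21 (not isolated), via trimethylsilyl ester 22 (not isolated)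
Conditions: LDA, THF, −78 °C; TMSCl/Et3N; −78 °C → rt, then 50 °C; aq. citric acid
Reagents that add atoms: chlorotrimethylsilane, C[Si](C)(C)Cl (its silyl group stays only in 21 and 22)
Why: Ireland–Claisen rearrangement of a tetrasubstituted silyl ketene acetal onto a 3,3-disubstituted allyl terminus, a known way to join two fully substituted carbons: it forms C4–C5 and turns the O–CH2–CH= unit into the second vinyl group, so neither ketene acetal nor dienol geometry matters, and C4 is set by face selection because allylic 1,3-strain holds C3a–H in the ketene acetal plane, the C3 ethyl group covers one face, and C7a turns only its hydrogen to the other face, from which the allyl terminus bonds to give (4R).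

Step 12
Reactants: 23 (2R)-3-ethenyl-3-ethyl-2-[(1R,4R,5S)-2-ethyl-4-methyl-5-(prop-1-en-2-yl)cyclopent-2-en-1-yl]-2-methylpent-4-enoic acid
Product: 24 methyl (2R)-3-ethenyl-3-ethyl-2-[(1R,4R,5S)-2-ethyl-4-methyl-5-(prop-1-en-2-yl)cyclopent-2-en-1-yl]-2-methylpent-4-enoate
Conditions: MeI, K2CO3, DMF, rt
Reagents that add atoms: iodomethane, CI
Why: SN2 O-alkylation of the carboxylate, which avoids any attack at the buried carbonyl carbon and removes the acidic proton that a Mo alkylidene would not tolerate.

Step 13
Reactants: 24 methyl (2R)-3-ethenyl-3-ethyl-2-[(1R,4R,5S)-2-ethyl-4-methyl-5-(prop-1-en-2-yl)cyclopent-2-en-1-yl]-2-methylpent-4-enoate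
Product: 25 methyl (1R,3aR,4R,5S,7aS)-5-ethenyl-3,5-diethyl-1,4,7-trimethyl-3a,4,5,7a-tetrahydro-1H-indene-4-carboxylate
Conditions: Mo(=N-2,6-iPr2C6H3)(=CHCMe2Ph)(2,5-Me2-pyrrolide)(OAr*) (cat., made in situ from the bis(pyrrolide) and the 3,3'-dibromo-2'-(TBSO)-5,5',6,6',7,7',8,8'-octahydro-1,1'-binaphth-2-ol enantiomer that delivers 25), C6H6, 0.01 M, 22 → 50 °C, N2, ethene vented
Reagents that add atoms: none
Why: Olefin metathesis through metallacyclobutanes: the Mo alkylidene exchanges onto one of the monosubstituted C5 vinyl groups, adds across the 1,1-disubstituted isopropenyl group on C7a, and collapses to C6=C7 and Mo=CH2, which carries the chain with loss of ethene. The closest known reaction type is the desymmetrising ring-closing metathesis of trienes whose quaternary carbon bears two vinyl groups, run with chiral Mo or Ru alkylidenes. The cyclohexene closes in the six-membered (1,7-diene) mode between the trans C3a and C7a arms, with C5 already gauche to C7a after step 11, and no other ring can form because the two vinyl groups share one carbon and the trisubstituted C2=C3 bond is inert. C5 becomes stereogenic only here: loading on either vinyl group is reversible, so the outcome is decided in the ring-closing metallacyclobutane, where the chiral aryloxide and the stereogenic Mo centre distinguish the two half-chair arrangements. The substrate leans the same way, since the closure to 25 puts the flat spectator vinyl group pseudo-axial (beside C3a–H, anti to the axial C4 methyl) and the ethyl group pseudo-equatorial, but this bias is small and the catalyst must supply the rest. The unstrained trisubstituted C6=C7 bond is not expected to reopen, so the selection between the diastereotopic vinyl groups is kinetic and ethene is simply removed.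

Step 14
Reactants: 25 methyl (1R,3aR,4R,5S,7aS)-5-ethenyl-3,5-diethyl-1,4,7-trimethyl-3a,4,5,7a-tetrahydro-1H-indene-4-carboxylate; 26 (E)-β-bromostyrene
Product: 27 methyl (1R,3aR,4R,5S,7aS)-3,5-diethyl-1,4,7-trimethyl-5-[(1E,3E)-4-phenylbuta-1,3-dien-1-yl]-3a,4,5,7a-tetrahydro-1H-indene-4-carboxylate
Conditions: Pd(OAc)2 (cat.), n-Bu4NCl, K2CO3, DMF, 80 °C
Reagents that add atoms: none
Why: Heck reaction of an alkenyl bromide with a terminal alkene: the styryl group adds to the open CH2 terminus, C5 carries no hydrogen so syn β-hydride elimination can only give the conjugated (E)-C1'=C2' bond, the C3'=C4' geometry comes from 26, and the trisubstituted ring alkenes are too hindered to insert.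

Step 15
Reactants: 27 methyl (1R,3aR,4R,5S,7aS)-3,5-diethyl-1,4,7-trimethyl-5-[(1E,3E)-4-phenylbuta-1,3-dien-1-yl]-3a,4,5,7a-tetrahydro-1H-indene-4-carboxylate
Product: 28 (1R,3aR,4R,5S,7aS)-3,5-diethyl-1,4,7-trimethyl-5-[(1E,3E)-4-phenylbuta-1,3-dien-1-yl]-3a,4,5,7a-tetrahydro-1H-indene-4-carboxylic acid
Conditions: NaSEt, DMF, 90 °C; then 1 M HCl
Reagents that add atoms: none
Why: Nucleophilic (SN2) demethylation by thiolate at the ester methyl carbon, which does not depend on access to the hindered carbonyl and touches no stereocentre or alkene.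

Compound list
1 | (S)-4-(tert-butyldimethylsilyloxy)cyclopent-2-en-1-one | O=C1C[C@H](O[Si](C)(C)C(C)(C)C)C=C1 | starting material
2 | isopropenylmagnesium bromide | C=C(C)[Mg]Br | starting material
3 | bromomagnesium (3R,4S)-4-(tert-butyldimethylsilyloxy)-3-(prop-1-en-2-yl)cyclopent-1-en-1-olate | Br[Mg]OC1=C[C@H](C(C)=C)[C@@H](O[Si](C)(C)C(C)(C)C)C1 | intermediate (not isolated)
4 | (2S,3R,4S)-4-(tert-butyldimethylsilyloxy)-2-methyl-3-(prop-1-en-2-yl)cyclopentan-1-one | O=C1[C@@H](C)[C@H](C(C)=C)[C@@H](O[Si](C)(C)C(C)(C)C)C1 | intermediate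
5 | (4R,5S)-5-methyl-4-(prop-1-en-2-yl)cyclopent-2-en-1-one | O=C1[C@@H](C)[C@H](C(C)=C)C=C1 | intermediate
6 | (4S,5S)-2-iodo-5-methyl-4-(prop-1-en-2-yl)cyclopent-2-en-1-one | O=C1[C@@H](C)[C@H](C(C)=C)C=C1I | intermediate
7 | ethylzinc bromide | CC[Zn]Br | starting material
8 | (4R,5S)-2-ethyl-5-methyl-4-(prop-1-en-2-yl)cyclopent-2-en-1-one | O=C1[C@@H](C)[C@H](C(C)=C)C=C1CC | intermediate
9 | (1S,4R,5S)-2-ethyl-5-methyl-4-(prop-1-en-2-yl)cyclopent-2-en-1-ol (OH cis to methyl, trans to isopropenyl) | O[C@H]1[C@@H](C)[C@H](C(C)=C)C=C1CC | intermediate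
10 | propanoyl chloride | CCC(=O)Cl | starting material
11 | (1S,4R,5S)-2-ethyl-5-methyl-4-(prop-1-en-2-yl)cyclopent-2-en-1-yl propanoate | CCC(=O)O[C@H]1[C@@H](C)[C@H](C(C)=C)C=C1CC | intermediate
12 | (E)-O-trimethylsilyl ketene acetal of 11 | C/C=C(/O[Si](C)(C)C)O[C@H]1[C@@H](C)[C@H](C(C)=C)C=C1CC | intermediate (not isolated)
13 | trimethylsilyl ester of 14 | CCC1=C[C@@H](C)[C@H](C(C)=C)[C@H]1C(C)C(=O)O[Si](C)(C)C | intermediate (not isolated)
14 | 2-[(1S,4R,5S)-2-ethyl-4-methyl-5-(prop-1-en-2-yl)cyclopent-2-en-1-yl]propanoic acid (α-carbon undefined) | CCC1=C[C@@H](C)[C@H](C(C)=C)[C@H]1C(C)C(=O)O | intermediate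
15 | pent-2-yn-1-ol | CCC#CCO | starting material
16 | sodium salt of the five-membered O–Al–C3 alkenyl aluminate with two 2-methoxyethoxy ligands | CCC1=CCO[Al-]1(OCCOC)OCCOC.[Na+] | intermediate (not isolated)
17 | (Z)-3-iodopent-2-en-1-ol | CC/C(I)=C/CO | intermediate
18 | vinylboronic acid pinacol ester | C=CB1OC(C)(C)C(C)(C)O1 | starting material
19 | (2Z)-3-ethylpenta-2,4-dien-1-ol | CC/C(C=C)=C/CO | intermediate
20 | (2Z)-3-ethylpenta-2,4-dien-1-yl ester of 14 | CCC1=C[C@@H](C)[C@H](C(C)=C)[C@H]1C(C)C(=O)OC/C=C(/CC)C=C | intermediate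
21 | O-trimethylsilyl ketene acetal of 20 (E/Z at the ketene acetal undefined, of no consequence) | CCC1=C[C@@H](C)[C@H](C(C)=C)[C@H]1C(C)=C(O[Si](C)(C)C)OC/C=C(/CC)C=C | intermediate (not isolated)
22 | trimethylsilyl ester of 23 | CCC1=C[C@@H](C)[C@H](C(C)=C)[C@H]1[C@@](C)(C(=O)O[Si](C)(C)C)C(CC)(C=C)C=C | intermediate (not isolated)
23 | (2R)-3-ethenyl-3-ethyl-2-[(1R,4R,5S)-2-ethyl-4-methyl-5-(prop-1-en-2-yl)cyclopent-2-en-1-yl]-2-methylpent-4-enoic acid | CCC1=C[C@@H](C)[C@H](C(C)=C)[C@H]1[C@@](C)(C(=O)O)C(CC)(C=C)C=C | intermediate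
24 | methyl ester of 23 (metathesis precursor) | CCC1=C[C@@H](C)[C@H](C(C)=C)[C@H]1[C@@](C)(C(=O)OC)C(CC)(C=C)C=C | intermediate
25 | methyl (1R,3aR,4R,5S,7aS)-5-ethenyl-3,5-diethyl-1,4,7-trimethyl-3a,4,5,7a-tetrahydro-1H-indene-4-carboxylate | CCC1=C[C@@H](C)[C@@H]2C(C)=C[C@@](C=C)(CC)[C@](C)(C(=O)OC)[C@@H]12 | intermediate
26 | (E)-β-bromostyrene | Br/C=C/c1ccccc1 | starting material
27 | methyl ester of 28 | CCC1=C[C@@H](C)[C@@H]2C(C)=C[C@@](/C=C/C=C/c3ccccc3)(CC)[C@](C)(C(=O)OC)[C@@H]12 | intermediate
28 | (1R,3aR,4R,5S,7aS)-3,5-diethyl-1,4,7-trimethyl-5-[(1E,3E)-4-phenylbuta-1,3-dien-1-yl]-3a,4,5,7a-tetrahydro-1H-indene-4-carboxylic acid | CCC1=C[C@@H](C)[C@@H]2C(C)=C[C@@](/C=C/C=C/c3ccccc3)(CC)[C@](C)(C(=O)O)[C@@H]12 | target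

Total step count: 15. Longest linear sequence: 13 (steps 1–7 and 10–15); steps 8 and 9 form the side branch.

Steps most likely to fail

Step 13. The catalyst may not discriminate well enough between the two diastereotopic vinyl groups, or closure onto the isopropenyl group may stall beside the two quaternary carbons. The fallback sets out from 19, 26 and 14 and comes back at 27. It makes C5 stereogenic before the ring is closed.
- Heck coupling of 19 with 26 at the unhindered diene terminus should give (2Z,4E,6E)-3-ethyl-7-phenylhepta-2,4,6-trien-1-ol F1.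
- Steglich esterification of F1 with 14 gives the trienyl ester F2.
- LDA in THF followed by TMSCl should give the (E)-silyl ketene acetal F3, with the cyclopentenyl group cis to the allylic oxygen.
- F3 rearranges through a chair to the trimethylsilyl ester F4, which is hydrolysed to the acid F5. C4 is set as in step 11, and C5 follows from the two double-bond geometries.
- MeI/K2CO3 gives the methyl ester F6. Its single vinyl group is closed onto the isopropenyl group with the achiral catalyst (H2IMes)(PCy3)Cl2Ru=CHPh to give 27, so step 14 is bypassed as well.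

Step 11. Face selection at the ketene acetal carbon may be poor, or enolisation next to the cyclopentenyl group may be slow. The fallback sets out from 19, 10 and 9 and comes back at 23. It reverses the order of the two sigmatropic shifts, so that C4–C5 is made on an achiral fragment and C4 is set when C3a–C4 forms.
- Acylation of 19 with 10 gives (2Z)-3-ethylpenta-2,4-dien-1-yl propanoate F7.
- LDA/TMSCl gives its silyl ketene acetal F8, which rearranges to the trimethylsilyl ester F9. Hydrolysis gives racemic 3-ethenyl-3-ethyl-2-methylpent-4-enoic acid F10.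
- DCC/DMAP coupling of F10 with 9 gives the cyclopentenyl ester F11.
- LDA in THF and TMSCl should give the silyl ketene acetal F12, with the tert-alkyl group cis to the ring oxygen.
- A suprafacial chair-like shift across the cyclopentene leads to 22 and, after hydrolysis, to 23. A boat would push the tert-alkyl group under the ring.
- C4 then depends on the ketene acetal geometry, which can be switched by enolising in THF/HMPA.

Step 14. Carbopalladation of the vinyl group next to two quaternary carbons may be too slow, so that self-coupling of the bromide takes over. The fallback sets out from 25 and 18 and comes back at 27.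
- Cross-metathesis of 25 with 18, using (H2IMes)(PCy3)Cl2Ru=CHPh in CH2Cl2 at 40 °C, should give the (E)-alkenyl pinacol boronate F13.
- Suzuki–Miyaura coupling of F13 with 26 (Pd(PPh3)4, K2CO3, THF/H2O) joins C2'–C3' with retention of both alkene geometries.

Further compounds
F1 | step 13 | (2Z,4E,6E)-3-ethyl-7-phenylhepta-2,4,6-trien-1-ol | OC/C=C(/CC)\C=C\C=C\c1ccccc1
F2 | step 13 | (2Z,4E,6E)-3-ethyl-7-phenylhepta-2,4,6-trien-1-yl ester of 14 | CCC1=C[C@@H](C)[C@H](C(C)=C)[C@H]1C(C)C(=O)OC/C=C(/CC)\C=C\C=C\c2ccccc2
F3 | step 13 | (E)-O-trimethylsilyl ketene acetal of F2 | CCC1=C[C@@H](C)[C@H](C(C)=C)[C@H]1/C(C)=C(/O[Si](C)(C)C)OC/C=C(/CC)\C=C\C=C\c2ccccc2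
F4 | step 13 | trimethylsilyl ester of F5 | CCC1=C[C@@H](C)[C@H](C(C)=C)[C@H]1[C@@](C)(C(=O)O[Si](C)(C)C)[C@](CC)(C=C)/C=C/C=C/c2ccccc2
F5 | step 13 | (2R,3R,4E,6E)-3-ethenyl-3-ethyl-2-[(1R,4R,5S)-2-ethyl-4-methyl-5-(prop-1-en-2-yl)cyclopent-2-en-1-yl]-2-methyl-7-phenylhepta-4,6-dienoic acid | CCC1=C[C@@H](C)[C@H](C(C)=C)[C@H]1[C@@](C)(C(=O)O)[C@](CC)(C=C)/C=C/C=C/c2ccccc2
F6 | step 13 | methyl ester of F5 | CCC1=C[C@@H](C)[C@H](C(C)=C)[C@H]1[C@@](C)(C(=O)OC)[C@](CC)(C=C)/C=C/C=C/c2ccccc2
F7 | step 11 | (2Z)-3-ethylpenta-2,4-dien-1-yl propanoate | CCC(=O)OC/C=C(/CC)C=C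
F8 | step 11 | O-trimethylsilyl ketene acetal of F7 | CC=C(O[Si](C)(C)C)OC/C=C(/CC)C=C
F9 | step 11 | trimethylsilyl ester of F10 | CCC(C=C)(C=C)C(C)C(=O)O[Si](C)(C)C
F10 | step 11 | 3-ethenyl-3-ethyl-2-methylpent-4-enoic acid (racemic) | CCC(C=C)(C=C)C(C)C(=O)O
F11 | step 11 | (1S,4R,5S)-2-ethyl-5-methyl-4-(prop-1-en-2-yl)cyclopent-2-en-1-yl ester of F10 | CCC(C=C)(C=C)C(C)C(=O)O[C@H]1[C@@H](C)[C@H](C(C)=C)C=C1CC
F12 | step 11 | O-trimethylsilyl ketene acetal of F11, tert-alkyl group trans to OSiMe3 | CCC(C=C)(C=C)/C(C)=C(/O[Si](C)(C)C)O[C@H]1[C@@H](C)[C@H](C(C)=C)C=C1CC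
F13 | step 14 | (E)-2-(pinacolboryl)ethenyl analogue of 25 at C5 | CCC1=C[C@@H](C)[C@@H]2C(C)=C[C@@](/C=C/B3OC(C)(C)C(C)(C)O3)(CC)[C@](C)(C(=O)OC)[C@@H]12
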